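**Plan**

Numbering: C1 quaternary (CH3, CH2O), C2 and C3 cyclobutane CH, C4 ketone, C5=C6(CH3), C7 cyclobutane CH, C8 quaternary (CH3), C9 CH–O, C10 CH2, C11 CH–O; ring A = cyclobutane C2–C3–C8–C7, ring B = enone ring, ring C = seven-membered ring.
Enabling feature: C2 and C8, the 1,3-related carbons of ring A, are spanned by C1–C11–C10–C9 on the face opposite the C4–C5–C6 bridge. Rings A and C thus form a bicyclo[4.1.1]octane, the formal adduct of a 1,3-diene across the central C2–C8 bond of a bicyclo[1.1.0]butane whose wing carbons C3 and C7 are already tied by C4–C6.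
Cuts: the three angelate C–O bonds; then C5=C6 (back to a saturated C4 ketone), the C8 methyl (back to an acyl group) and C11–OH (back to a ketone); finally C1–C2 and C8–C9 together, giving a 1,3-bis(silyloxy)diene and a bridged acyl bicyclobutane.
Forward order: ring B comes from (S)-5-methylcyclohexenone; carbene C–H insertion closes the bicyclobutane (latent ring A); the annulation closes ring C; enone and esters come last. The diene is a three-step side arm.
Stereochemistry: the chiral-pool methyl centre plus the choice of carboxylated bridgehead fix the absolute sense of the core (the centre is erased when C5=C6 forms). C2/C8 follow from exo-face topology, C1/C9 from diene geometry under a chiral copper catalyst, C11 from hydroxyl-directed reduction.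

Key step: step 9

Assumption: (S)-5-methylcyclohex-2-en-1-one is bought as a chiral-pool enone (otherwise three routine steps from (S)-pulegone); in 3 and 4 the ring-fusion centres are left open because both alkene faces react and both isomers converge in step 3.

**Route**

Step 1
Reactants: 1 (S)-5-methylcyclohex-2-en-1-one
Product: 2 (S)-9-methyl-1,4-dioxaspiro[4.5]dec-6-ene
Conditions: TMSOCH2CH2OTMS, TMSOTf (2 mol%), CH2Cl2, −78 °C; pyridine quench
Reagents that add atoms: 1,2-bis(trimethylsilyloxy)ethane, C[Si](C)(C)OCCO[Si](C)(C)C
Why: Noyori ketalisation under aprotic TMSOTf catalysis at low temperature should ketalise the enone without moving the double bond (protic glycol conditions would isomerise it), and it creates no stereocentre.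

Step 2
Reactants: 2 (S)-9-methyl-1,4-dioxaspiro[4.5]dec-6-ene
Product: 3 7',7'-dibromo-4'-methylspiro[[1,3]dioxolane-2,2'-bicyclo[4.1.0]heptane]
Conditions: CHBr3, KOtBu, pentane, −10 → 0 °C
Reagents that add atoms: bromoform, BrC(Br)Br
Why: Dibromocarbene from α-elimination of bromoform adds to the cis-disubstituted ring alkene in a stereospecific [2+1] cyclopropanation; either face may be attacked (anti to the pseudo-axial ketal oxygen should dominate), which is immaterial because both diastereomers give the same product in step 3.

Step 3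
Reactants: 3 7',7'-dibromo-4'-methylspiro[[1,3]dioxolane-2,2'-bicyclo[4.1.0]heptane]
Product: 5 5'-methylspiro[[1,3]dioxolane-2,3'-tricyclo[4.1.0.0(2,7)]heptane], via bromolithio carbenoid 4 (not isolated)
Conditions: MeLi, Et2O, −78 → 0 °C
Reagents that add atoms: none
Why: Bromine–lithium exchange and α-elimination give a cyclopropylidene that inserts transannularly into a C–H bond of the ring CH2 flanking the cyclopropane (the classical carbenoid route to tricyclo[4.1.0.0(2,7)]heptanes); the other flanking carbon is the hydrogen-free ketal carbon, so only this bridged bicyclobutane can form, and the methyl centre is untouched.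

Step 4
Reactants: 5 5'-methylspiro[[1,3]dioxolane-2,3'-tricyclo[4.1.0.0(2,7)]heptane]
Product: 7 bridgehead carboxylic acid of 5 (carboxyl anti to the methyl group), via bridgehead lithium compound 6 (not isolated)
Conditions: n-BuLi, TMEDA, Et2O, 0 °C → rt; CO2, −78 °C; cold 1 M HCl to pH 3; chromatography
Reagents that add atoms: carbon dioxide, O=C=O
Why: Bridgehead metalation of the s-rich bicyclobutane C–H bond and carboxylation are established for the parent tricycloheptane; the two bridgeheads differ only through the remote methyl group, so no useful preference is expected, and acid 7 (methyl on the side of the remaining bridgehead hydrogen) has to be separated from its bridgehead isomer, this choice fixing the absolute sense of the core once C6 becomes trigonal.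

Step 5
Reactants: 7 bridgehead carboxylic acid; 8 3,5-dimethylpyrazole
Product: 9 bridged acyl bicyclobutane (N-acyl-3,5-dimethylpyrazole of 7)
Conditions: EDC·HCl, DMAP (cat.), CH2Cl2, 0 °C → rt
Reagents that add atoms: none
Why: Carbodiimide coupling with the pyrazole NH is the usual way to bidentate N-acyl pyrazoles of bicyclobutane acids, and the strained ring is inert to these neutral conditions.

Step 6
Reactants: 10 4-hydroxy-3-methylbutan-2-one (racemic)
Product: 11 4-(tert-butyldimethylsilyloxy)-3-methylbutan-2-one
Conditions: TBSCl, imidazole, DMF, 0 °C → rt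
Reagents that add atoms: tert-butyldimethylsilyl chloride, CC(C)(C)[Si](C)(C)Cl
Why: Imidazole-mediated silylation of the primary hydroxyl is too mild to cause retro-aldol cleavage or β-elimination.

Step 7
Reactants: 11 4-(tert-butyldimethylsilyloxy)-3-methylbutan-2-one
Product: 13 (Z)-5-(tert-butyldimethylsilyloxy)-1-hydroxy-4-methylpent-1-en-3-one, via lithium enolate 12 (not isolated)
Conditions: LiN(iPr)2, THF, −78 °C; HCO2CH2CF3, −78 °C → rt; aq. NH4Cl
Reagents that add atoms: 2,2,2-trifluoroethyl formate, O=COCC(F)(F)F
Why: Kinetic deprotonation at the methyl group and crossed Claisen condensation with the activated formate give the β-keto aldehyde as its chelated Z-enol, the low temperature keeping the β-silyloxy enolate from eliminating; the racemic centre is erased in step 8.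

Step 8
Reactants: 13 (Z)-5-(tert-butyldimethylsilyloxy)-1-hydroxy-4-methylpent-1-en-3-one
Product: 14 (1E,3Z)-5-(tert-butyldimethylsilyloxy)-4-methyl-1,3-bis(trimethylsilyloxy)penta-1,3-diene
Conditions: TMSOTf (2.3 equiv), Et3N, Et2O, 0 °C → rt
Reagents that add atoms: trimethylsilyl trifluoromethanesulfonate, C[Si](C)(C)OS(=O)(=O)C(F)(F)F
Why: TMSOTf/Et3N silylates the enol oxygen and then enolises the vinylogous ester at its only α-hydrogen (soft enolisation); the disubstituted enol ether should equilibrate to E, and at the tetrasubstituted double bond the larger CH2OTBS group is expected cis to the small OTMS group with the methyl cis to the vinyl group (3Z), the arrangement that relays the C1 configuration in step 9.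

Step 9
Reactants: 9 bridged acyl bicyclobutane; 14 bis(silyloxy)diene
Product: 16 tricyclic C9-hydroxy C11-ketone carrying the C8 acyl pyrazole, via bis-silyl cycloadduct 15 (not isolated)
Conditions: Cu(OTf)2 (10 mol%), tBu-bisoxazoline (12 mol%; the antipode that gives 15), 4 Å MS, CH2Cl2, −40 → −20 °C; then aq. citric acid, THF, 0 °C
Reagents that add atoms: none
Why: Proposed new method: the divalent copper–bisoxazoline chelate binds the acyl pyrazole through carbonyl oxygen and N2 and polarises the C2–C8 bond toward a C8 copper enolate and an electron-poor, flattening C2; the tetrasubstituted enol ether carbon (future C1) of the s-cis diene bonds to C2 and the enolate then adds to the oxocarbenium-activated terminus C9 (Mukaiyama–Michael), the closest known reaction type being the Lewis acid-catalysed formal (4+3) annulation of monocyclic acyl bicyclo[1.1.0]butanes with silyl dienol ethers, together with chiral copper-catalysed cycloadditions of bicyclobutane acyl pyrazoles. Ring C closes as a seven-membered ring by 7-(enolexo)-endo-trig attack of the enolate on C9, leaving C10=C11 as the silyl enol ether 15, which is hydrolysed on work-up. C2 and C8 are set by topology, because a four-carbon bridge can span them only on the exo face opposite the C4–C6 bridge; C1 and C9 are tied to each other by the diene geometry (CH2OTBS and the C9 silyloxy group both point outward in the s-cis diene and are added suprafacially), and their sense relative to the unsymmetrical bridge is left to the ligand, which must hold the diene over the C3 side. The step needs bonding at C2 on the exo lobe of the bent central bond, whereas nucleophiles normally enter acyl bicyclobutanes along the back (endo) lobe; in 9 that trajectory runs between the dioxolane oxygen and the C6 methyl group and cannot lead to a bridged product, so only exo-face engagement is productive. It also needs vinylogous closure at C9 rather than direct closure at C11, which the quaternary C1 next to C11 should enforce.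

Step 10
Reactants: 16 tricyclic C9-hydroxy C11-ketone
Product: 17 C9,C11-anti diol
Conditions: Me4NBH(OAc)3, MeCN/AcOH, −30 °C
Reagents that add atoms: none
Why: Evans–Saksena reduction, in which the C9 hydroxyl exchanges onto boron and delivers hydride intramolecularly to the C11 ketone through a six-membered transition state, so that the new hydroxyl is anti to C9–OH as the target requires and the bias of the flanking quaternary C1 is overridden; acyl pyrazole and ketal are inert to this reagent.

Step 11
Reactants: 17 C9,C11-anti diol
Product: 18 C9,C11-bis(tert-butyldimethylsilyl) ether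
Conditions: TBSOTf, 2,6-lutidine, CH2Cl2, −78 → 0 °C
Reagents that add atoms: tert-butyldimethylsilyl trifluoromethanesulfonate, CC(C)(C)[Si](C)(C)OS(=O)(=O)C(F)(F)F
Why: The silyl triflate with 2,6-lutidine silylates even secondary alcohols flanked by quaternary carbons and masks both hydroxyls for the hydride steps that follow.

Step 12
Reactants: 18 bis(silyl ether) acyl pyrazole
Product: 19 C8 hydroxymethyl compound
Conditions: LiBH4, THF, 0 °C → rt
Reagents that add atoms: none
Why: N-Acyl pyrazoles are activated amides that LiBH4 reduces to primary alcohols with release of the pyrazole, while silyl ethers and the ketal are untouched.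

Step 13
Reactants: 19 C8 hydroxymethyl compound
Product: 21 C8 methyl compound, via primary triflate 20 (not isolated)
Conditions: Tf2O, pyridine, CH2Cl2, −78 → −20 °C; LiEt3BH, THF, −78 → 0 °C
Reagents that add atoms: none
Why: Deoxygenation through the primary triflate and SN2 hydride displacement with LiEt3BH, which reduces even neopentyl-type sulfonates, turns the former acyl carbon into the C8 methyl group; the triflate is made and consumed cold to avoid cyclobutylcarbinyl ionisation and ring expansion.

Step 14
Reactants: 21 C8 methyl compound (C4 ketal)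
Product: 22 C4 ketone
Conditions: PPTS, acetone/H2O, 50 °C
Reagents that add atoms: water, O
Why: Mild acid-catalysed ketal hydrolysis frees the C4 ketone while the hindered silyl ethers survive; the ketone can enolise only toward C5 because C3 is a cyclobutane bridgehead.

Step 15
Reactants: 22 C4 ketone
Product: 24 C5 bromo ketone, via trimethylsilyl enol ether 23 (not isolated)
Conditions: LiN(SiMe3)2, TMSCl, THF, −78 °C; NBS, −78 → 0 °C
Reagents that add atoms: N-bromosuccinimide, BrN1C(=O)CCC1=O
Why: Enolisation toward C5 (the only enolisable position), trapping as the silyl enol ether and bromination with NBS give the α-bromo ketone regiospecifically; the C5 configuration does not matter because bromide exchange equilibrates it in step 16.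

Step 16
Reactants: 24 C5 bromo ketone
Product: 25 enone tris(silyl ether)
Conditions: Li2CO3, LiBr, DMF, 120 °C
Reagents that add atoms: none
Why: Dehydrobromination with LiBr/Li2CO3 in hot DMF introduces C5=C6 (the only β-hydrogen is on the methyl-bearing C6, so the chiral-pool centre is removed here); this route is chosen because syn-eliminations of palladium enolates or selenoxides would need a C6 hydrogen on the accessible face, where the methyl group sits.

Step 17
Reactants: 25 enone tris(silyl ether)
Product: 26 enone triol
Conditions: HF (48% aq.), MeCN, rt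
Reagents that add atoms: none
Why: Aqueous HF in acetonitrile cleaves the one primary and two secondary silyl ethers without affecting the enone.

Step 18
Reactants: 26 enone triol; 27 angelic acid (4.5 equiv, all of it first converted into the mixed anhydride)
Product: 28 CNP0266467.1 (tris-angelate)
Conditions: 27 (4.5 equiv), 2,4,6-Cl3C6H2COCl (4.5 equiv), Et3N, toluene, rt; then 26, toluene, 80 °C
Reagents that add atoms: angelic 2,4,6-trichlorobenzoic anhydride, C/C=C(/C)C(=O)OC(=O)c1c(Cl)cc(Cl)cc1Cl
Why: Yamaguchi-type esterification in which the mixed anhydride preformed from the excess of 27 transfers one angeloyl group to each of the three hydroxyls (three equivalents of anhydride are consumed per triol), run in warm toluene without DMAP because this variant is known to preserve the Z geometry of angelates, whereas nucleophilic catalysts promote isomerisation to tiglates.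

**Compound list**

1 | (S)-5-methylcyclohex-2-en-1-one | C[C@H]1CC=CC(=O)C1 | starting material
2 | (S)-9-methyl-1,4-dioxaspiro[4.5]dec-6-ene | C[C@H]1CC=CC2(C1)OCCO2 | intermediate
3 | 7',7'-dibromo-4'-methylspiro[[1,3]dioxolane-2,2'-bicyclo[4.1.0]heptane] (methyl centre as in 2, both cyclopropane faces) | BrC1(Br)C2C1C1(OCCO1)C[C@@H](C)C2 | intermediate
4 | 7'-bromo-7'-lithio carbenoid of 3 | [Li]C1(Br)C2C1C1(OCCO1)C[C@@H](C)C2 | intermediate (not isolated)
5 | 5'-methylspiro[[1,3]dioxolane-2,3'-tricyclo[4.1.0.0(2,7)]heptane] (bridged bicyclobutane) | [C@H]12[C@@H]3C4(OCCO4)C[C@@H](C)[C@H]1[C@H]23 | intermediate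
6 | bridgehead lithium derivative of 5 (lithium anti to the methyl group) | [Li][C@]12[C@@H]3C4(OCCO4)C[C@@H](C)[C@H]1[C@H]23 | intermediate (not isolated)
7 | 5'-methylspiro[[1,3]dioxolane-2,3'-tricyclo[4.1.0.0(2,7)]heptane]-1'-carboxylic acid (carboxyl anti to the methyl group) | OC(=O)[C@]12[C@@H]3C4(OCCO4)C[C@@H](C)[C@H]1[C@H]23 | intermediate
8 | 3,5-dimethylpyrazole | Cc1cc(C)[nH]n1 | starting material
9 | N-acyl-3,5-dimethylpyrazole of 7 (bridged acyl bicyclobutane; C8 acyl, C2–H, C4 dioxolane, C6 methyl on the C2 side) | Cc1cc(C)n(n1)C(=O)[C@]12[C@@H]3C4(OCCO4)C[C@@H](C)[C@H]1[C@H]23 | intermediate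
10 | 4-hydroxy-3-methylbutan-2-one (racemic) | CC(CO)C(C)=O | starting material
11 | 4-(tert-butyldimethylsilyloxy)-3-methylbutan-2-one | CC(CO[Si](C)(C)C(C)(C)C)C(C)=O | intermediate
12 | lithium enolate of 11 (methyl side) | [Li]OC(=C)C(C)CO[Si](C)(C)C(C)(C)C | intermediate (not isolated)
13 | (Z)-5-(tert-butyldimethylsilyloxy)-1-hydroxy-4-methylpent-1-en-3-one | CC(CO[Si](C)(C)C(C)(C)C)C(=O)/C=C\O | intermediate
14 | (1E,3Z)-5-(tert-butyldimethylsilyloxy)-4-methyl-1,3-bis(trimethylsilyloxy)penta-1,3-diene | C[Si](C)(C)O/C=C/C(O[Si](C)(C)C)=C(/CO[Si](C)(C)C(C)(C)C)C | intermediate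
15 | cycloadduct as C10=C11 trimethylsilyl enol ether and C9 trimethylsilyl ether | CC(C)(C)[Si](C)(C)OC[C@]1(C)[C@@H]2[C@H]3C4(OCCO4)C[C@@H](C)[C@@H]2[C@@]3(C(=O)n4nc(C)cc4C)[C@H](O[Si](C)(C)C)C=C1O[Si](C)(C)C | intermediate (not isolated)
16 | tricyclic adduct: C1 (CH3, CH2OTBS), C9–OH, C11 ketone, C8 acyl pyrazole, C4 dioxolane, ring C anti to the C4–C6 bridge | CC(C)(C)[Si](C)(C)OC[C@]1(C)[C@@H]2[C@H]3C4(OCCO4)C[C@@H](C)[C@@H]2[C@@]3(C(=O)n4nc(C)cc4C)[C@H](O)CC1=O | intermediate
17 | C9,C11-anti diol of 16 | CC(C)(C)[Si](C)(C)OC[C@]1(C)[C@@H]2[C@H]3C4(OCCO4)C[C@@H](C)[C@@H]2[C@@]3(C(=O)n4nc(C)cc4C)[C@H](O)C[C@H]1O | intermediate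
18 | C9,C11-bis(TBS) ether of 17 | CC(C)(C)[Si](C)(C)OC[C@]1(C)[C@@H]2[C@H]3C4(OCCO4)C[C@@H](C)[C@@H]2[C@@]3(C(=O)n4nc(C)cc4C)[C@H](O[Si](C)(C)C(C)(C)C)C[C@H]1O[Si](C)(C)C(C)(C)C | intermediate
19 | C8 hydroxymethyl compound | CC(C)(C)[Si](C)(C)OC[C@]1(C)[C@@H]2[C@H]3C4(OCCO4)C[C@@H](C)[C@@H]2[C@@]3(CO)[C@H](O[Si](C)(C)C(C)(C)C)C[C@H]1O[Si](C)(C)C(C)(C)C | intermediate
20 | C8 CH2 triflate | CC(C)(C)[Si](C)(C)OC[C@]1(C)[C@@H]2[C@H]3C4(OCCO4)C[C@@H](C)[C@@H]2[C@@]3(COS(=O)(=O)C(F)(F)F)[C@H](O[Si](C)(C)C(C)(C)C)C[C@H]1O[Si](C)(C)C(C)(C)C | intermediate (not isolated)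
21 | C8 methyl compound (C4 dioxolane) | CC(C)(C)[Si](C)(C)OC[C@]1(C)[C@@H]2[C@H]3C4(OCCO4)C[C@@H](C)[C@@H]2[C@@]3(C)[C@H](O[Si](C)(C)C(C)(C)C)C[C@H]1O[Si](C)(C)C(C)(C)C | intermediate
22 | C4 ketone | CC(C)(C)[Si](C)(C)OC[C@]1(C)[C@@H]2[C@H]3C(=O)C[C@@H](C)[C@@H]2[C@@]3(C)[C@H](O[Si](C)(C)C(C)(C)C)C[C@H]1O[Si](C)(C)C(C)(C)C | intermediate
23 | C4=C5 trimethylsilyl enol ether | CC(C)(C)[Si](C)(C)OC[C@]1(C)[C@@H]2[C@H]3C(O[Si](C)(C)C)=C[C@@H](C)[C@@H]2[C@@]3(C)[C@H](O[Si](C)(C)C(C)(C)C)C[C@H]1O[Si](C)(C)C(C)(C)C | intermediate (not isolated)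
24 | C5 bromo ketone (C5 epimers) | CC(C)(C)[Si](C)(C)OC[C@]1(C)[C@@H]2[C@H]3C(=O)C(Br)[C@@H](C)[C@@H]2[C@@]3(C)[C@H](O[Si](C)(C)C(C)(C)C)C[C@H]1O[Si](C)(C)C(C)(C)C | intermediate
25 | enone tris(TBS) ether | CC(C)(C)[Si](C)(C)OC[C@]1(C)[C@@H]2[C@H]3C(=O)C=C(C)[C@@H]2[C@@]3(C)[C@H](O[Si](C)(C)C(C)(C)C)C[C@H]1O[Si](C)(C)C(C)(C)C | intermediate
26 | enone triol | OC[C@]1(C)[C@@H]2[C@H]3C(=O)C=C(C)[C@@H]2[C@@]3(C)[C@H](O)C[C@H]1O | intermediate
27 | angelic acid | C/C=C(/C)C(O)=O | starting material
28 | CNP0266467.1 | C/C=C(/C)C(=O)OC[C@]1(C)[C@@H]2[C@H]3C(=O)C=C(C)[C@@H]2[C@@]3(C)[C@H](OC(=O)/C(C)=C\C)C[C@H]1OC(=O)/C(C)=C\C | target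

**Count and risks**

Total: 18 steps. Longest linear sequence: 15 steps (steps 1–5 and 9–18); the diene arm (steps 6–8) is 3 steps.

Steps most likely to fail:

1. Step 9 (Proposed new method). The diene may bond to C2 along the usual endo trajectory, which gives open-chain cyclobutane adducts that cannot close ring C. The ligand may also fail to control the sense of C1/C9 relative to the bridge, or closure may occur at C11 instead of C9. Fallback, setting out from 9 (with 14) and returning at 16: C2 is made trigonal before the C1–C2 bond is formed. Radical addition of thiophenol to 9 (PhSH, AIBN) gives the C2 phenylthio cyclobutane F1. NCS gives the α-chloro sulfide F2. ZnBr2 ionises F2 to a planar C2 thionium ion, which the enol ether terminus of 14 alkylates from the open exo face (thionium–silyl enol ether alkylation), giving the β-silyloxy enone F3; its C1 epimers are separated here. Soft enolisation of the acyl pyrazole (TMSOTf, Et3N) closes ring C by intramolecular Mukaiyama–Michael addition, and mild acid gives the ring-closed sulfide F4. Bu3SnH/AIBN then removes sulfur to give 16.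

2. Step 4. The base may not discriminate between the two bridgehead C–H bonds, and the two acids may co-elute. Fallback, setting out from 5 and returning at 16: the mixed acids are coupled as in step 5, giving 9 together with the isomeric acyl pyrazole F5, and the mixture is used in step 9. F5 could form an adduct only by pressing its acyl group against the C6 methyl group, so it is expected to stay behind, and the separation is moved to 16, which differs far more from F5 than 9 does.

3. Step 18. Acylation of the two hindered secondary hydroxyls may be incomplete, and the angeloyl units may isomerise from Z to E under forcing conditions. Fallback, setting out from 26 and returning at 28: 26 is esterified with 2-[bis(2,2,2-trifluoroethoxy)phosphoryl]propanoic acid (DCC, DMAP) to the tris(phosphonopropionate) F6. Still–Gennari olefination with acetaldehyde (KN(SiMe3)2, 18-crown-6, THF, −78 °C) then builds the three Z-2-methylbut-2-enoates on the already attached esters.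

**Further compounds**

F1 | step 9 | C2 phenylthio cyclobutane (SPh syn to the C4–C6 bridge, C8–H acyl pyrazole) | Cc1cc(C)n(n1)C(=O)[C@@H]1[C@@H]2C3(OCCO3)C[C@@H](C)[C@H]1[C@H]2Sc1ccccc1
F2 | step 9 | C2 α-chloro sulfide (C2 epimers) | Cc1cc(C)n(n1)C(=O)[C@@H]1[C@@H]2C3(OCCO3)C[C@@H](C)[C@H]1C2(Cl)Sc1ccccc1
F3 | step 9 | C2-alkylated β-silyloxy enone (C1 on the exo face of C2, SPh retained) | Cc1cc(C)n(n1)C(=O)[C@@H]1[C@@H]2C3(OCCO3)C[C@@H](C)[C@H]1[C@]2(Sc1ccccc1)[C@@](C)(CO[Si](C)(C)C(C)(C)C)C(=O)/C=C/O[Si](C)(C)C
F4 | step 9 | ring-closed sulfide (16 with SPh on C2) | CC(C)(C)[Si](C)(C)OC[C@]1(C)[C@]2(Sc5ccccc5)[C@H]3C4(OCCO4)C[C@@H](C)[C@@H]2[C@@]3(C(=O)n4nc(C)cc4C)[C@H](O)CC1=O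
F5 | step 4 | isomeric acyl pyrazole (acyl on the bridgehead syn to the methyl group) | [C@H]12[C@@H]3C4(OCCO4)C[C@@H](C)[C@H]1[C@]23C(=O)n1nc(C)cc1C
F6 | step 18 | tris(phosphonopropionate) of 26 | CC(C(=O)OC[C@]1(C)[C@@H]2[C@H]3C(=O)C=C(C)[C@@H]2[C@@]3(C)[C@H](OC(=O)C(C)P(=O)(OCC(F)(F)F)OCC(F)(F)F)C[C@H]1OC(=O)C(C)P(=O)(OCC(F)(F)F)OCC(F)(F)F)P(=O)(OCC(F)(F)F)OCC(F)(F)F
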